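Time was the first setting I turned by hand: waiting longer gains X for as long as X is made faster than it goes on to E. But in the dusk run X fell from 15.5 % at 25.0 s to 8.2 % at 120 s, so the limit of 2.5 min stood well past the peak I read. Next came L: by hand, doubling L leaves the percentages alone if the steps are first order in L, and the readings agreed, with peaks of 14.9 % in spring and 15.5 % in dusk. Both runs held the same c(Z), so they showed nothing of how the feed of X depends on Z, and I assumed by hand that it goes with c(Z). How long the feed lasts could be read: in the spring run X + E stood at 18.1 % at 25.0 s but at 21.2 % at 60.0 s, so the feed faded within the run.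

| flask | L | Z | remark | time |
|---|---|---|---|---|
| spring | 0.54 M | 0.54 M | the very flask that is asked about, followed so far |  |
| dusk | 0.27 M | 0.54 M | run made earlier |  |
| flask | 0.54 M | 0.540 M |  | 2.5 min |

| run | time / s | X / % | E / % |
|---|---|---|---|
| spring | 10.0 | 9.8 | 1.0 |
| spring | 12.0 | 10.8 | 0.7 |
| spring | 20.0 | 13.6 | 2.0 |
| spring | 25.0 | 14.7 | 3.4 |
| spring | 40.0 | 14.9 | 5.4 |
| spring | 60.0 | 12.6 | 8.6 |
| dusk | 10.0 | 10.3 | 1.0 |
| dusk | 12.0 | 11.6 | 1.0 |
| dusk | 25.0 | 15.5 | 2.9 |
| dusk | 40.0 | 15.0 | 6.0 |
| dusk | 60.0 | 13.6 | 10.0 |
| dusk | 120 | 8.2 | 16.4 |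

(each reading ± 0.5 percentage points)

* the best time, 2.5 min at the latest, for X
* the amount of X, in percent of the L charged, at that time

- the numbers in the tables scatter with a standard deviation of 0.5 percentage points

I therefore carried one number. In the spring run, the peak of X divided by the opening feed (X + E at the first reading, per unit time) gave 13.8 s, my holding time: how long the opening feed would have to run to make the peak. The dusk run gave 13.7 s. The spring readings peaked later than that, between 25.0 s and 40.0 s, so the feed was dying, and I would have committed to about 14.9 % in that span.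

The forecast said 15.2 % at 0.57 min, on the ground that “X peaks where the dying feed equals this drain”.

The flask gives 14.4 % at 0.534 min, and both forecast values lie within tolerance.

    L + Z ⇌ X (K = 2.06 M⁻¹, k = 0.0302 M⁻¹ s⁻¹)
    X ⇌ E + Q (K = 0.340 M, k = 0.0124 s⁻¹)
    D ⇌ Q, rate k3*(cs3 - [Q]) while solid is left; crystals form when [Q] > cs3 (solubility = 0.300 M, k = 0.280 s⁻¹)
    2 Z → G (k = 0.0510 M⁻¹ s⁻¹)
    L + Q → J (k = 0.00453 M⁻¹ s⁻¹)

At 0.189 min the flask was using Z in the conversion into G 2.1 times as fast as in the forward step to X. At the best time, 29.1 % of its Z remained, and the computed peak over the spring opening feed gives 13.3 s, close to the holding time.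

With 0.92 M of Z in the neighbour flask, a feed that goes with c(Z) and the same holding time give 25.4 %. The computed peak there is 18.9 %, less than that, which corresponds to a holding time of 10.3 s.

The data are calculated with made-up constants.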